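**Plan**

1. Retrosynthesis: the O–Si bond is cut last. In the ring, both bonds of the ketone carbon (C1–C6 and C1–C2) are cut, C1 leaves as carbon monoxide and C6 is tied back to C4, which gives a 1-nonadecyl-2-vinylcyclopropyl silyl ether. The vinyl C=C, the two ring bonds of the cyclopropane CH2, the enol O–Si bond and the C4–C5 bond of a β-keto ester chain are then cut in turn.
2. Forward: the C23 chain is joined first (acetoacetate dianion plus C18 bromide), the three-membered ring is made next (step 4), and the six-membered ring arises last, in one operation, from that ring, its vinyl group and CO (step 7).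
3. Enabling feature: the vinylcyclopropane. The strained C2–C3 σ bond of the three-membered ring lies beside the vinyl π bond on C2, so zerovalent iron can open it to an allyl/alkyl pair; the freed C3H2 takes up CO and becomes the CH2 next to the ketone, with ring strain as the driving force.
4. Stereochemistry: the carbinol carbon is set in step 4 by ligand-controlled, hydroxyl-directed methylene transfer to a geometrically pure E enol ether. No bond to it is broken afterwards; the second cyclopropane stereocenter is temporary and is erased in step 7.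
5. Helpers: the triethylsilyl group (keeps the cyclopropanol closed, removed in step 8), the CH2OH handle (directs step 4, then becomes the vinyl group) and the three-membered ring itself (consumed in step 7).

Key step: step 7

Assumption: O-silylation of the β-keto ester under amine (non-chelating) conditions is taken to give the E enol ether as the main isomer; the ligand enantiomer in step 4 is chosen for this geometry.

Step 1
Reactants: 1 methyl acetoacetate (methyl 3-oxobutanoate); 2 1-bromooctadecane
Product: 3 methyl 3-oxodocosanoate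
Conditions: NaH (1.1 equiv), THF, 0 °C; n-BuLi (1.05 equiv), 0 °C; then 2, 0 °C → rt; then 1 M HCl
Reagents that add atoms: none
Why: The sodium lithium dianion of 1 reacts at its terminal (γ) carbon with the primary bromide in an SN2 reaction (acetoacetate dianion γ-alkylation), which places the C19 chain on the ketone carbon; no stereocenter is formed.

Step 2
Reactants: 3 methyl 3-oxodocosanoate
Product: 4 methyl (2E)-3-(triethylsilyloxy)docos-2-enoate
Conditions: Et3SiOTf (1.2 equiv), Et3N (1.5 equiv), CH2Cl2, −78 → 0 °C; E isomer purified on Et3N-deactivated silica, geometry to be checked by NOE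
Reagents that add atoms: triethylsilyl trifluoromethanesulfonate, CC[Si](CC)(CC)OS(=O)(=O)C(F)(F)F
Why: Silylation of the ketone oxygen of the amine-generated, non-chelated enolate (silyl enol ether formation) should give the push–pull enol ether with the silyloxy group trans to the ester; no stereocenter is formed, but this geometry decides the configuration set in step 4.

Step 3
Reactants: 4 methyl (2E)-3-(triethylsilyloxy)docos-2-enoate
Product: 5 (2E)-3-(triethylsilyloxy)docos-2-en-1-ol
Conditions: i-Bu2AlH (2.3 equiv), CH2Cl2, −78 °C; aq. potassium sodium tartrate; used promptly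
Reagents that add atoms: none
Why: 1,2-Reduction of the vinylogous carbonate ester (DIBAL-H ester reduction) should give the allylic alcohol without touching the enol ether, and the trans relation of OSiEt3 and CH2OH rules out silyl transfer to the new alkoxide; no stereocenter is formed.

Step 4
Reactants: 5 (2E)-3-(triethylsilyloxy)docos-2-en-1-ol
Product: 6 [(1S,2R)-2-nonadecyl-2-(triethylsilyloxy)cyclopropyl]methanol
Conditions: Zn(CH2I)2·DME (2.2 equiv, from Et2Zn, CH2I2 and DME), (4S,5S)-2-butyl-N,N,N′,N′-tetramethyl-1,3,2-dioxaborolane-4,5-dicarboxamide (1.2 equiv), CH2Cl2, −10 °C → rt; diethanolamine work-up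
Reagents that add atoms: diiodomethane, ICI
Why: In this asymmetric Simmons–Smith cyclopropanation with a chiral dioxaborolane ligand, the zinc alkoxide of 5 binds ligand and carbenoid so that CH2 is delivered to one face of the enol ether; the stereospecific syn addition turns the E geometry into the trans relation of OSiEt3 and CH2OH, and the (S,S) ligand should set both ring stereocenters as (1S,2R).

Step 5
Reactants: 6 [(1S,2R)-2-nonadecyl-2-(triethylsilyloxy)cyclopropyl]methanol
Product: 7 (1R,2R)-2-nonadecyl-2-(triethylsilyloxy)cyclopropane-1-carbaldehyde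
Conditions: n-Pr4N[RuO4] (5 mol %), N-methylmorpholine N-oxide (1.5 equiv), 4 Å molecular sieves, CH2Cl2, 0 °C → rt; filtered and used at once
Reagents that add atoms: none
Why: Ley–Griffith oxidation of the primary alcohol under neutral conditions should give the aldehyde without opening the donor–acceptor cyclopropane; both stereocenters are untouched (the descriptor at C1 changes only through the priority rules).

Step 6
Reactants: 7 (1R,2R)-2-nonadecyl-2-(triethylsilyloxy)cyclopropane-1-carbaldehyde
Product: 8 triethyl{[(1R,2S)-2-ethenyl-1-nonadecylcyclopropyl]oxy}silane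
Conditions: Ph3PCH3Br (1.5 equiv), KN(SiMe3)2 (1.4 equiv), THF, 0 °C; then 7, −78 → 0 °C
Reagents that add atoms: methyltriphenylphosphonium bromide, C[P+](c1ccccc1)(c1ccccc1)c1ccccc1.[Br-]
Why: Wittig methylenation with the non-stabilized ylide should convert the aldehyde into the vinyl group at low temperature before any ring opening; the carbinol stereocenter is untouched, and epimerization at the vinyl-bearing carbon would be without consequence.

Step 7
Reactants: 8 triethyl{[(1R,2S)-2-ethenyl-1-nonadecylcyclopropyl]oxy}silane
Product: 10 (5S)-5-nonadecyl-5-(triethylsilyloxy)cyclohex-2-en-1-one, via (5R)-5-nonadecyl-5-(triethylsilyloxy)cyclohex-3-en-1-one 9 (not isolated)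
Conditions: Fe(CO)5 (1.5 equiv, re-formed under CO), CO (1 atm), i-PrOH, hν (350 nm, Pyrex), rt; then DBU (0.2 equiv), CH2Cl2, 0 °C
Reagents that add atoms: carbon monoxide, [C-]#[O+] (delivered through pentacarbonyliron, Fe(CO)5, [Fe].[C-]#[O+].[C-]#[O+].[C-]#[O+].[C-]#[O+].[C-]#[O+], which is refilled from the CO atmosphere)
Why: Proposed new method: UV photolysis of Fe(CO)5 gives Fe(CO)4, which binds the vinyl group of 8 and lets zerovalent iron insert into the strained C2–C3 bond of the three-membered ring to give a σ-alkyl/π-allyl iron tricarbonyl with C3H2 on iron; migration of this CH2 to a carbonyl ligand forms the acyl–CH2 bond, and reductive elimination of the acyl group with the allyl terminus closes the six-membered ring as β,γ-enone 9, which DBU conjugates to 10. The closest known reaction type is the Fe(CO)5-mediated [5+1] carbonylation of alkyl-substituted alkenylcyclopropanes to cyclohexenones, which opens the less substituted ring bond and keeps the configuration of the substituted ring carbon; a ring carbon that carries a silyloxy group has not been used in it. The ring is closed in a formal [5+1] mode, five carbons from the vinylcyclopropane and one from CO, through a ferracyclohexene and its acyl homologue. No new stereocenter is formed: C1 of 8 keeps its configuration because none of its bonds is broken, and the temporary stereocenter C2 becomes sp2 in 9 and CH2 in 10. The step needs cleavage of C2–C3 and not of C1–C2, which the fully substituted C1 (C19 chain and OSiEt3) should secure, since insertion there would give a crowded tertiary α-silyloxyalkyl iron; it also needs the cyclopropanol to stay closed, which the triethylsilyl ether secures. Conjugation must occur without loss of silanol and aromatization, hence catalytic DBU at 0 °C.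

Step 8
Reactants: 10 (5S)-5-nonadecyl-5-(triethylsilyloxy)cyclohex-2-en-1-one
Product: 11 (5S)-5-hydroxy-5-nonadecylcyclohex-2-en-1-one (CNP0103007.1)
Conditions: HF·pyridine, pyridine, THF, 0 °C
Reagents that add atoms: none
Why: Fluoride-induced cleavage of the tertiary triethylsilyl ether (desilylation) under pyridine-buffered conditions should free the alcohol without loss of water from the β-hydroxy ketone; the stereocenter is untouched.

**Compound list**

1 | methyl acetoacetate (methyl 3-oxobutanoate) | CC(=O)CC(=O)OC | starting material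
2 | 1-bromooctadecane | CCCCCCCCCCCCCCCCCCBr | starting material
3 | methyl 3-oxodocosanoate | CCCCCCCCCCCCCCCCCCCC(=O)CC(=O)OC | intermediate
4 | methyl (2E)-3-(triethylsilyloxy)docos-2-enoate | CCCCCCCCCCCCCCCCCCC/C(O[Si](CC)(CC)CC)=C\C(=O)OC | intermediate
5 | (2E)-3-(triethylsilyloxy)docos-2-en-1-ol | CCCCCCCCCCCCCCCCCCC/C(O[Si](CC)(CC)CC)=C\CO | intermediate
6 | [(1S,2R)-2-nonadecyl-2-(triethylsilyloxy)cyclopropyl]methanol | CCCCCCCCCCCCCCCCCCC[C@@]1(O[Si](CC)(CC)CC)C[C@H]1CO | intermediate
7 | (1R,2R)-2-nonadecyl-2-(triethylsilyloxy)cyclopropane-1-carbaldehyde | CCCCCCCCCCCCCCCCCCC[C@@]1(O[Si](CC)(CC)CC)C[C@H]1C=O | intermediate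
8 | triethyl{[(1R,2S)-2-ethenyl-1-nonadecylcyclopropyl]oxy}silane | CCCCCCCCCCCCCCCCCCC[C@@]1(O[Si](CC)(CC)CC)C[C@H]1C=C | intermediate
9 | (5R)-5-nonadecyl-5-(triethylsilyloxy)cyclohex-3-en-1-one | CCCCCCCCCCCCCCCCCCC[C@]1(O[Si](CC)(CC)CC)C=CCC(=O)C1 | intermediate (not isolated)
10 | (5S)-5-nonadecyl-5-(triethylsilyloxy)cyclohex-2-en-1-one | CCCCCCCCCCCCCCCCCCC[C@]1(O[Si](CC)(CC)CC)CC=CC(=O)C1 | intermediate
11 | (5S)-5-hydroxy-5-nonadecylcyclohex-2-en-1-one | CCCCCCCCCCCCCCCCCCC[C@]1(O)CC=CC(=O)C1 | target

Total step count: 8. Longest linear sequence: 8 steps (from 1 and 2).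

**Steps most likely to fail**

Step 7 (Proposed new method). What may go wrong: insertion of iron into the oxygen-bearing C1–C2 bond, opening of the three-membered ring to diene–iron complexes without uptake of CO, or loss of triethylsilanol with aromatization during the base-induced conjugation. The fallback uses known chemistry, closes the ring at C2=C3 by olefin metathesis and brings in the ketone carbon as an acryloyl anion equivalent; it sets out from 2 and comes back at 11. The dianion of 2-methylprop-2-en-1-ol (n-BuLi, TMEDA, Et2O) is alkylated with 2 to give 2-methylidenehenicosan-1-ol F1. Sharpless asymmetric epoxidation (Ti(OiPr)4, D-(−)-diethyl tartrate, t-BuOOH, 4 Å sieves, CH2Cl2, −20 °C) should give [(2R)-2-nonadecyloxiran-2-yl]methanol F2. CH2=CHMgBr with catalytic CuI should open the epoxide at CH2 to (2S)-2-nonadecylpent-4-ene-1,2-diol F3. Selective tosylation of the primary hydroxyl (TsCl, Et3N, catalytic Bu2SnO) gives (2S)-2-hydroxy-2-nonadecylpent-4-en-1-yl 4-methylbenzenesulfonate F4, and K2CO3 in MeOH closes it to (2S)-2-nonadecyl-2-(prop-2-en-1-yl)oxirane F5. 1-Lithio-1-methoxyallene (methoxyallene, n-BuLi, THF, −40 °C → rt) should open F5 at CH2 to (5S)-3-methoxy-5-nonadecylocta-1,2,7-trien-5-ol F6. Mild aqueous acid (oxalic acid, THF/H2O, 0 °C) hydrolyses the allenyl ether to (5S)-5-hydroxy-5-nonadecylocta-1,7-dien-3-one F7. Ring-closing metathesis (second-generation Grubbs catalyst RuCl2(=CHPh)(PCy3)(H2IMes), CH2Cl2, 40 °C) should then give 11 directly.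

Step 4. What may go wrong: methylene transfer that is not guided by the zinc alkoxide–ligand complex (the enol ether is very electron-rich), hence poor facial selectivity, or ionization of the allylic C–O bond and loss of the silyl group under ZnI2. The fallback makes the ring by catalytic asymmetric carbene transfer to a 1,1-disubstituted enol ether, so that no enol ether geometry is involved; it sets out from 3 and comes back at 6. Dealkoxycarbonylation of 3 (LiCl, wet DMSO, 150 °C, Krapcho reaction) gives henicosan-2-one F8. Kinetic enolization and silylation (LiN(i-Pr)2, THF, −78 °C; Et3SiCl) give triethyl(henicos-1-en-2-yloxy)silane F9. Slow addition of ethyl diazoacetate in the presence of CuOTf and 2,2′-(propane-2,2-diyl)bis[(4S)-4-tert-butyl-4,5-dihydro-1,3-oxazole] (CH2Cl2, rt) should give ethyl (1R,2R)-2-nonadecyl-2-(triethylsilyloxy)cyclopropane-1-carboxylate F10. It forms together with its separable cis isomer, ethyl (1R,2S)-2-nonadecyl-2-(triethylsilyloxy)cyclopropane-1-carboxylate F11, which is discarded. LiAlH4 (Et2O, 0 °C) reduces F10 to 6.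

Step 6 (with the aldehyde made in step 5). What may go wrong: opening of the donor–acceptor cyclopropane at the aldehyde stage (silyl loss followed by retro-aldol-type ring opening, or ring enlargement to a dihydrofuran) before the olefination is complete. The fallback reverses the roles of the olefination partners, so that no cyclopropanecarbaldehyde is made; it sets out from 6 and comes back at 8. Mitsunobu reaction of 6 with 1-phenyl-1H-tetrazole-5-thiol (PPh3, DIAD, THF, 0 °C) gives 5-({[(1R,2R)-2-nonadecyl-2-(triethylsilyloxy)cyclopropyl]methyl}sulfanyl)-1-phenyl-1H-tetrazole F12. Oxidation (mCPBA, NaHCO3, CH2Cl2, 0 °C → rt) gives 5-({[(1R,2R)-2-nonadecyl-2-(triethylsilyloxy)cyclopropyl]methyl}sulfonyl)-1-phenyl-1H-tetrazole F13. Deprotonation with KN(SiMe3)2 (THF, −78 °C) and addition of monomeric formaldehyde (Julia–Kocienski olefination) should give 8.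

**Further compounds**

F1 | step 7 | 2-methylidenehenicosan-1-ol | CCCCCCCCCCCCCCCCCCCC(=C)CO
F2 | step 7 | [(2R)-2-nonadecyloxiran-2-yl]methanol | CCCCCCCCCCCCCCCCCCC[C@@]1(CO)CO1
F3 | step 7 | (2S)-2-nonadecylpent-4-ene-1,2-diol | CCCCCCCCCCCCCCCCCCC[C@@](O)(CO)CC=C
F4 | step 7 | (2S)-2-hydroxy-2-nonadecylpent-4-en-1-yl 4-methylbenzenesulfonate | CCCCCCCCCCCCCCCCCCC[C@@](O)(COS(=O)(=O)c1ccc(C)cc1)CC=C
F5 | step 7 | (2S)-2-nonadecyl-2-(prop-2-en-1-yl)oxirane | CCCCCCCCCCCCCCCCCCC[C@]1(CC=C)CO1
F6 | step 7 | (5S)-3-methoxy-5-nonadecylocta-1,2,7-trien-5-ol | CCCCCCCCCCCCCCCCCCC[C@](O)(CC=C)CC(OC)=C=C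
F7 | step 7 | (5S)-5-hydroxy-5-nonadecylocta-1,7-dien-3-one | CCCCCCCCCCCCCCCCCCC[C@](O)(CC=C)CC(=O)C=C
F8 | step 4 | henicosan-2-one | CCCCCCCCCCCCCCCCCCCC(C)=O
F9 | step 4 | triethyl(henicos-1-en-2-yloxy)silane | CCCCCCCCCCCCCCCCCCCC(=C)O[Si](CC)(CC)CC
F10 | step 4 | ethyl (1R,2R)-2-nonadecyl-2-(triethylsilyloxy)cyclopropane-1-carboxylate | CCCCCCCCCCCCCCCCCCC[C@@]1(O[Si](CC)(CC)CC)C[C@H]1C(=O)OCC
F11 | step 4 | ethyl (1R,2S)-2-nonadecyl-2-(triethylsilyloxy)cyclopropane-1-carboxylate | CCCCCCCCCCCCCCCCCCC[C@]1(O[Si](CC)(CC)CC)C[C@H]1C(=O)OCC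
F12 | step 6 | 5-({[(1R,2R)-2-nonadecyl-2-(triethylsilyloxy)cyclopropyl]methyl}sulfanyl)-1-phenyl-1H-tetrazole | CCCCCCCCCCCCCCCCCCC[C@@]1(O[Si](CC)(CC)CC)C[C@H]1CSc2nnnn2-c2ccccc2
F13 | step 6 | 5-({[(1R,2R)-2-nonadecyl-2-(triethylsilyloxy)cyclopropyl]methyl}sulfonyl)-1-phenyl-1H-tetrazole | CCCCCCCCCCCCCCCCCCC[C@@]1(O[Si](CC)(CC)CC)C[C@H]1CS(=O)(=O)c2nnnn2-c2ccccc2
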